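**Plan**

- Numbering: cyclopentene C1–C5 (C1 and C5 ring-fusion carbons, methyl on C4); cycloheptane C1, C10, C9, C8, C7, C6, C5 (methylene on C10, OH on C6); oxolane O, C11–C14 (C11 on C7, acetoxy carbon C15 on C14). β is the face of H-5.
- Enabling feature: C10 lies between C1 and C9 and the oxolane hangs on C7, so a C9–C10–C1 oxyallyl cation and a C5=C6–C7=C8 diene bearing the oxolane on C7, linked through C2–C4, map onto the whole seven-membered ring and close the five-membered ring with it.
- Cuts: C1–C5 and C8–C9 (the (4+3) step), then C6–C7 of the diene (enol triflate plus alkenylborane) and C9–C10 (chloromethyl ketone from an ester).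
- Forward: a glutarate chain gains the alkyne (C5, C6) and a C4 carbinol, is joined to the oxolane fragment as the diene and homologated to the chloromethyl ketone. The five- and seven-membered rings then form together; the oxolane is present from the start.
- Stereochemistry: C11 and C14 come from (2R,5S)-linalool oxide. C4 is set by asymmetric transfer hydrogenation and relays to C5 and C1 (cycloaddition), C7 (hydroboration) and C6 (hydride reduction). It is then oxidised to the ketone that becomes the C3=C4 methyl alkene.

Key step: step 10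

Assumption: (2R,5S)-furanoid linalool oxide is taken as purchasable in single-isomer form.
Assumption: the C4 silyloxy group is taken to end up trans to the C5–C6 bond in the cycloaddition; since C4 is later erased, the opposite sense would be served by the (R,R)-catalyst in step 2.

**Step 1**
Reactants: 1 methyl 5-chloro-5-oxopentanoate; 2 bis(trimethylsilyl)acetylene
Product: 3 methyl 5-oxo-7-(trimethylsilyl)hept-6-ynoate
Conditions: AlCl3 (1.1 equiv), CH2Cl2, 0 °C
Reagents that add atoms: none
Why: Friedel–Crafts-type acylation of the bis-silylalkyne, in which the AlCl3-activated acid chloride replaces one silyl group ipso and the remaining C–Si bond blocks a second acylation, while the methyl ester is inert.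

**Step 2**
Reactants: 3 methyl 5-oxo-7-(trimethylsilyl)hept-6-ynoate
Product: 4 methyl (5S)-5-hydroxy-7-(trimethylsilyl)hept-6-ynoate
Conditions: RuCl[(S,S)-TsNCHPhCHPhNH2](η6-p-cymene) (1 mol%), i-PrOH, rt
Reagents that add atoms: none
Why: Noyori asymmetric transfer hydrogenation of an alkynyl ketone, in which the (S,S)-configured ruthenium amido catalyst uses the alkyne as the π-recognition group and should deliver hydride to the face giving the (S)-carbinol (C4), leaving the ester untouched.

**Step 3**
Reactants: 4 methyl (5S)-5-hydroxy-7-(trimethylsilyl)hept-6-ynoate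
Product: 5 methyl (5S)-5-(triethylsilyloxy)-7-(trimethylsilyl)hept-6-ynoate
Conditions: Et3SiCl, imidazole, CH2Cl2, 0 °C
Reagents that add atoms: chlorotriethylsilane, CC[Si](Cl)(CC)CC
Why: Imidazole-promoted silyl ether formation, run directly on the crude carbinol so that the δ-hydroxy ester cannot lactonise, with no change at C4.

**Step 4**
Reactants: 5 methyl (5S)-5-(triethylsilyloxy)-7-(trimethylsilyl)hept-6-ynoate
Product: 6 methyl (5S)-5-(triethylsilyloxy)hept-6-ynoate
Conditions: K2CO3 (0.2 equiv), MeOH, 0 °C, short contact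
Reagents that add atoms: none
Why: Methoxide-induced protodesilylation of the alkynylsilane is much faster than attack on the secondary triethylsilyl ether, so the terminal alkyne should be released selectively.

**Step 5**
Reactants: 7 (2R,5S)-furanoid linalool oxide
Product: 8 2-[(2R,5S)-5-ethenyl-5-methyloxolan-2-yl]propan-2-yl acetate
Conditions: Ac2O, Et3N, DMAP (0.2 equiv), CH2Cl2, rt → 40 °C
Reagents that add atoms: acetic anhydride, CC(=O)OC(C)=O
Why: DMAP-catalysed acylation, the standard way to esterify a tertiary alcohol, touching neither oxolane stereocentre.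

**Step 6**
Reactants: 8 2-[(2R,5S)-5-ethenyl-5-methyloxolan-2-yl]propan-2-yl acetate
Product: 9 2-[(2R,5S)-5-acetyl-5-methyloxolan-2-yl]propan-2-yl acetate
Conditions: PdCl2[2-(4,5-dihydrooxazol-2-yl)quinoline] (5 mol%), AgSbF6 (12.5 mol%), 70% aq. t-BuOOH, CH2Cl2, 0 °C → rt
Reagents that add atoms: tert-butyl hydroperoxide, CC(C)(C)OO
Why: Wacker-type oxidation with a hydroperoxide as oxidant, in which the quinoline–oxazoline palladium catalyst enforces Markovnikov peroxypalladation and so should suppress the aldehyde that allylic oxygen substituents favour under chloride/copper conditions.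

**Step 7**
Reactants: 9 2-[(2R,5S)-5-acetyl-5-methyloxolan-2-yl]propan-2-yl acetate
Product: 11 1-[(2S,5R)-5-(2-acetoxypropan-2-yl)-2-methyloxolan-2-yl]ethenyl trifluoromethanesulfonate, via potassium enolate 10 (not isolated)
Conditions: KN(SiMe3)2 (1.1 equiv), THF, −78 °C; then PhNTf2, −78 → 0 °C
Reagents that add atoms: N-phenylbis(trifluoromethanesulfonimide), O=S(=O)(N(c1ccccc1)S(=O)(=O)C(F)(F)F)C(F)(F)F
Why: Enolate O-triflation, in which the ketone can enolise only toward its methyl group (the other α-carbon is fully substituted) and one equivalent of base at −78 °C leaves the less acidic acetate alone, giving a single 2-triflyloxy-1-alkene.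

**Step 8**
Reactants: 6 methyl (5S)-5-(triethylsilyloxy)hept-6-ynoate; 11 1-[(2S,5R)-5-(2-acetoxypropan-2-yl)-2-methyloxolan-2-yl]ethenyl trifluoromethanesulfonate
Product: 13 methyl (5S,6E)-8-[(2S,5R)-5-(2-acetoxypropan-2-yl)-2-methyloxolan-2-yl]-5-(triethylsilyloxy)nona-6,8-dienoate, via alkenylborane 12 (not isolated)
Conditions: Cy2BH (1.1 equiv), THF, 0 °C → rt; then 11, Pd(PPh3)4 (5 mol%), aq. K3PO4, THF, 50 °C
Reagents that add atoms: none
Why: Hydroboration followed by Suzuki–Miyaura coupling, in which syn anti-Markovnikov addition of the dialkylborane to the terminal alkyne fixes the (E)-C5=C6 geometry and zerovalent palladium joins the alkenyl group to the enol triflate carbon C7, giving the 2-substituted diene without touching C4, C11 or C14.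

**Step 9**
Reactants: 13 methyl (5S,6E)-8-[(2S,5R)-5-(2-acetoxypropan-2-yl)-2-methyloxolan-2-yl]-5-(triethylsilyloxy)nona-6,8-dienoate
Product: 14 (6S,7E)-9-[(2S,5R)-5-(2-acetoxypropan-2-yl)-2-methyloxolan-2-yl]-1-chloro-6-(triethylsilyloxy)deca-7,9-dien-2-one
Conditions: ICH2Cl (1.5 equiv), MeLi·LiBr (1.4 equiv), THF/Et2O, −78 °C; AcOH quench at −78 °C
Reagents that add atoms: chloroiodomethane, ClCI
Why: Acylation of chloromethyllithium generated by iodine–lithium exchange in the presence of the ester, whose tetrahedral adduct is stable at −78 °C and releases the chloromethyl ketone on acidic quench, the hindered tertiary acetate reacting far more slowly than the unhindered methyl ester.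

**Step 10**
Reactants: 14 (6S,7E)-9-[(2S,5R)-5-(2-acetoxypropan-2-yl)-2-methyloxolan-2-yl]-1-chloro-6-(triethylsilyloxy)deca-7,9-dien-2-one
Product: 16 trans-fused hydroazulenone (C10 ketone, C6=C7 alkene bearing the oxolane on C7, 4β-triethylsilyloxy, H-1 α, H-5 β), via oxyallyl cation 15 (not isolated)
Conditions: NaOCH2CF3 (2 equiv), CF3CH2OH, 0.01 M, 0 °C → rt
Reagents that add atoms: none
Why: Trifluoroethoxide removes a C1 proton of 14 and the enolate expels chloride from C9 to give the oxyallyl cation 15 (C9–C10–C1), which adds across the termini C5 and C8 of the s-cis diene, either in concert or by C1–C5 bonding followed by C9–C8 closure of the allyl cation/enolate pair. This is an intramolecular oxyallyl-cation (4+3) cycloaddition of the Föhlisch type, the known class in which α-halo ketones with a three-atom tether to a diene give hydroazulenones. The cyclopentane closes in the 5-exo mode through C2–C4 as the C1–C5 bond forms and the cycloheptenone closes when C9 bonds to C8, the two rings arising from one (4+3) event that leaves the C6=C7 alkene. C5 is controlled by the C4 stereocentre: in the envelope-like five-ring closure the triethylsilyloxy group lies pseudo-equatorial and anti to the diene, so C1 adds to the C5 face that places C4–O trans to C5–C6 (cis to H-5). C1 follows from the extended approach of the tethered cation and, being α to the C10 carbonyl, is also equilibrated by the alkoxide to the trans fusion, in which both ring-fusion bonds are equatorial on the seven-membered ring. The step needs cycloaddition to outrun solvent capture and Favorskii contraction and needs one diene face to react; high dilution in the ionising, weakly nucleophilic alcohol, the s-cis bias that the fully substituted C11 imposes on the 2-substituted diene and the adjacent C4 stereocentre are what secure this.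

**Step 11**
Reactants: 16 trans-fused hydroazulenone
Product: 18 6α,10-diol (H-7 α, oxolane 7β, 4β-triethylsilyloxy; C10 carbinol as an epimer mixture), via organoborane 17 (not isolated)
Conditions: BH3·THF (3 equiv), THF, 0 °C → rt; then NaBO3·4H2O, THF/H2O, rt
Reagents that add atoms: sodium perborate, [Na+].[O-]OB=O
Why: Hydroboration–oxidation, in which borane adds syn across C6=C7 with boron on the less substituted C6 and hydrogen on C7 from the α face, opposite the 4β-silyloxy group that stands over the β face at C6, so that H-7 becomes α (oxolane β), while the 6α-carbinol and the epimeric C10 carbinol from concurrent ketone reduction are both re-oxidised in the next step.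

**Step 12**
Reactants: 18 6α,10-diol
Product: 19 6,10-dione (H-1 α, H-5 β, H-7 α, 4β-triethylsilyloxy)
Conditions: Dess–Martin periodinane (3 equiv), NaHCO3, CH2Cl2, 0 °C → rt
Reagents that add atoms: none
Why: Dess–Martin oxidation under buffered, non-basic conditions turns both carbinols into ketones without epimerising C1, C5 or C7, whose all-equatorial arrangement on the cycloheptanedione should in any case be the thermodynamic one.

**Step 13**
Reactants: 19 6,10-dione
Product: 20 10-methylene-6-ketone
Conditions: Zn, CH2Br2, TiCl4 (pre-formed reagent), THF/CH2Cl2, 0 °C → rt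
Reagents that add atoms: dibromomethane, BrCBr
Why: Lombardo methylenation is non-basic and sterically discriminating, so the C10 carbonyl (flanked by CH2 and CH) should react while the C6 carbonyl, wedged between the ring-fusion methine and C7 bearing the fully substituted C11, the acetate and the α-stereocentres stay intact.

**Step 14**
Reactants: 20 10-methylene-6-ketone
Product: 21 6β-carbinol (OH cis to H-5 and to the 7β-oxolane)
Conditions: LiBH(s-Bu)3, THF, −78 °C
Reagents that add atoms: none
Why: Ketone reduction with a bulky trialkylborohydride, which should attack C6 from the α face, away from the 4β-silyloxy group and the 7β-oxolanyl substituent, giving the 6β-carbinol cis to the α-branch as such hydrides do with α-substituted cycloalkanones.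

**Step 15**
Reactants: 21 6β-carbinol
Product: 22 6β-(tert-butyldimethylsilyl) ether
Conditions: t-BuMe2SiOTf, 2,6-lutidine, CH2Cl2, −78 → 0 °C
Reagents that add atoms: tert-butyldimethylsilyl trifluoromethanesulfonate, CC(C)(C)[Si](C)(C)OS(=O)(=O)C(F)(F)F
Why: Silylation with a silyl triflate and a hindered pyridine base, the standard method for a crowded secondary carbinol, installing a group that outlasts the triethylsilyl ether on C4.

**Step 16**
Reactants: 22 6β-(tert-butyldimethylsilyl) ether
Product: 23 4β-carbinol (6β-silyl ether retained)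
Conditions: pyridinium p-toluenesulfonate (0.2 equiv), MeOH/CH2Cl2, 0 °C
Reagents that add atoms: none
Why: Differential silyl ether cleavage, since acid-catalysed methanolysis of a triethylsilyl ether is far faster than that of a hindered tert-butyldimethylsilyl ether and the mild acid should not isomerise the exocyclic alkene.

**Step 17**
Reactants: 23 4β-carbinol
Product: 24 4-ketone (cyclopentanone, 6β-silyl ether)
Conditions: Dess–Martin periodinane, NaHCO3, CH2Cl2, 0 °C → rt
Reagents that add atoms: none
Why: Dess–Martin oxidation gives the cyclopentanone, and with C6 held as its silyl ether no 1,3-dicarbonyl arises, so C5 keeps its configuration under the buffered conditions.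

**Step 18**
Reactants: 24 4-ketone
Product: 26 C3=C4 enol triflate, via potassium enolate 25 (not isolated)
Conditions: KN(SiMe3)2 (1.05 equiv), THF, −78 °C; then PhNTf2, −78 → −20 °C
Reagents that add atoms: N-phenylbis(trifluoromethanesulfonimide), O=S(=O)(N(c1ccccc1)S(=O)(=O)C(F)(F)F)C(F)(F)F
Why: Kinetic enolate formation and O-triflation, in which the hindered amide base removes a proton from the C3 methylene and not from the ring-fusion methine C5 (which would open an elimination of the C6 silyloxy group), placing the double bond at C3=C4.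

**Step 19**
Reactants: 26 C3=C4 enol triflate
Product: 27 6-O-(tert-butyldimethylsilyl) ether of the target
Conditions: Me2Zn (2 equiv), Pd(PPh3)4 (5 mol%), THF, 0 °C → rt
Reagents that add atoms: dimethylzinc, C[Zn]C
Why: Negishi cross-coupling of the alkenyl triflate with a methylzinc reagent under zerovalent palladium catalysis replaces the triflate by methyl without moving the C3=C4 bond and tolerates the tertiary acetate.

**Step 20**
Reactants: 27 6-O-(tert-butyldimethylsilyl) ether of the target
Product: 28 CNP0302132.4
Conditions: HF·pyridine, pyridine, THF, 0 °C → rt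
Reagents that add atoms: none
Why: Fluoride-mediated desilylation under buffered conditions should free the 6β-hydroxyl without acyl migration, acetate loss or isomerisation of either alkene.

**Compound list**

1 | methyl 5-chloro-5-oxopentanoate | COC(=O)CCCC(Cl)=O | starting material
2 | bis(trimethylsilyl)acetylene | C[Si](C)(C)C#C[Si](C)(C)C | starting material
3 | methyl 5-oxo-7-(trimethylsilyl)hept-6-ynoate | COC(=O)CCCC(=O)C#C[Si](C)(C)C | intermediate
4 | methyl (5S)-5-hydroxy-7-(trimethylsilyl)hept-6-ynoate | COC(=O)CCC[C@H](O)C#C[Si](C)(C)C | intermediate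
5 | methyl (5S)-5-(triethylsilyloxy)-7-(trimethylsilyl)hept-6-ynoate | COC(=O)CCC[C@H](O[Si](CC)(CC)CC)C#C[Si](C)(C)C | intermediate
6 | methyl (5S)-5-(triethylsilyloxy)hept-6-ynoate | COC(=O)CCC[C@H](O[Si](CC)(CC)CC)C#C | intermediate
7 | (2R,5S)-furanoid linalool oxide, 2-[(2R,5S)-5-ethenyl-5-methyloxolan-2-yl]propan-2-ol (vinyl and hydroxypropyl groups cis) | C=C[C@]1(C)CC[C@H](C(C)(C)O)O1 | starting material
8 | 2-[(2R,5S)-5-ethenyl-5-methyloxolan-2-yl]propan-2-yl acetate | C=C[C@]1(C)CC[C@H](C(C)(C)OC(C)=O)O1 | intermediate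
9 | 2-[(2R,5S)-5-acetyl-5-methyloxolan-2-yl]propan-2-yl acetate | CC(=O)[C@]1(C)CC[C@H](C(C)(C)OC(C)=O)O1 | intermediate
10 | potassium enolate of 9 (not isolated) | [K+].[O-]C(=C)[C@]1(C)CC[C@H](C(C)(C)OC(C)=O)O1 | intermediate
11 | 1-[(2S,5R)-5-(2-acetoxypropan-2-yl)-2-methyloxolan-2-yl]ethenyl trifluoromethanesulfonate | C=C(OS(=O)(=O)C(F)(F)F)[C@]1(C)CC[C@H](C(C)(C)OC(C)=O)O1 | intermediate
12 | methyl (5S,6E)-7-(dicyclohexylboryl)-5-(triethylsilyloxy)hept-6-enoate (not isolated) | COC(=O)CCC[C@H](O[Si](CC)(CC)CC)/C=C/B(C1CCCCC1)C1CCCCC1 | intermediate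
13 | methyl (5S,6E)-8-[(2S,5R)-5-(2-acetoxypropan-2-yl)-2-methyloxolan-2-yl]-5-(triethylsilyloxy)nona-6,8-dienoate | COC(=O)CCC[C@H](O[Si](CC)(CC)CC)/C=C/C(=C)[C@]1(C)CC[C@H](C(C)(C)OC(C)=O)O1 | intermediate
14 | (6S,7E)-9-[(2S,5R)-5-(2-acetoxypropan-2-yl)-2-methyloxolan-2-yl]-1-chloro-6-(triethylsilyloxy)deca-7,9-dien-2-one (cycloaddition precursor) | ClCC(=O)CCC[C@H](O[Si](CC)(CC)CC)/C=C/C(=C)[C@]1(C)CC[C@H](C(C)(C)OC(C)=O)O1 | intermediate
15 | oxyallyl cation (C9–C10–C1 zwitterion) from 14 (not isolated) | [CH2+]C([O-])=CCC[C@H](O[Si](CC)(CC)CC)/C=C/C(=C)[C@]1(C)CC[C@H](C(C)(C)OC(C)=O)O1 | intermediate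
16 | trans-fused hydroazulenone: C10 ketone, C6=C7 alkene with the oxolane on C7, 4β-triethylsilyloxy (cis to H-5), H-1 α, H-5 β | O=C1CCC([C@]2(C)CC[C@H](C(C)(C)OC(C)=O)O2)=C[C@@H]2[C@@H](O[Si](CC)(CC)CC)CC[C@@H]12 | intermediate
17 | 6α-boryl 10-boryloxy adduct of 16 (not isolated; C10 configuration open) | BOC1CC[C@@H]([C@]2(C)CC[C@H](C(C)(C)OC(C)=O)O2)[C@H](B)[C@@H]2[C@@H](O[Si](CC)(CC)CC)CC[C@@H]12 | intermediate
18 | 6α,10-diol: H-7 α, oxolane 7β, 4β-triethylsilyloxy, trans-fused; C10 carbinol an epimer mixture (left open in the SMILES) | OC1CC[C@@H]([C@]2(C)CC[C@H](C(C)(C)OC(C)=O)O2)[C@H](O)[C@@H]2[C@@H](O[Si](CC)(CC)CC)CC[C@@H]12 | intermediate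
19 | 6,10-dione: H-1 α, H-5 β, H-7 α, 4β-triethylsilyloxy | O=C1CC[C@@H]([C@]2(C)CC[C@H](C(C)(C)OC(C)=O)O2)C(=O)[C@@H]2[C@@H](O[Si](CC)(CC)CC)CC[C@@H]12 | intermediate
20 | 10-methylene-6-ketone, 4β-triethylsilyloxy | C=C1CC[C@@H]([C@]2(C)CC[C@H](C(C)(C)OC(C)=O)O2)C(=O)[C@@H]2[C@@H](O[Si](CC)(CC)CC)CC[C@@H]12 | intermediate
21 | 10-methylene-6β-carbinol, 4β-triethylsilyloxy | C=C1CC[C@@H]([C@]2(C)CC[C@H](C(C)(C)OC(C)=O)O2)[C@@H](O)[C@@H]2[C@@H](O[Si](CC)(CC)CC)CC[C@@H]12 | intermediate
22 | 6β-(tert-butyldimethylsilyloxy)-4β-(triethylsilyloxy) bis-silyl ether | C=C1CC[C@@H]([C@]2(C)CC[C@H](C(C)(C)OC(C)=O)O2)[C@@H](O[Si](C)(C)C(C)(C)C)[C@@H]2[C@@H](O[Si](CC)(CC)CC)CC[C@@H]12 | intermediate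
23 | 4β-carbinol, 6β-(tert-butyldimethylsilyloxy) | C=C1CC[C@@H]([C@]2(C)CC[C@H](C(C)(C)OC(C)=O)O2)[C@@H](O[Si](C)(C)C(C)(C)C)[C@@H]2[C@@H](O)CC[C@@H]12 | intermediate
24 | 4-ketone, 6β-(tert-butyldimethylsilyloxy) | C=C1CC[C@@H]([C@]2(C)CC[C@H](C(C)(C)OC(C)=O)O2)[C@@H](O[Si](C)(C)C(C)(C)C)[C@@H]2C(=O)CC[C@@H]12 | intermediate
25 | potassium C3=C4 enolate of 24 (not isolated) | [K+].C=C1CC[C@@H]([C@]2(C)CC[C@H](C(C)(C)OC(C)=O)O2)[C@@H](O[Si](C)(C)C(C)(C)C)[C@@H]2C([O-])=CC[C@@H]12 | intermediate
26 | C3=C4 enol triflate (triflate on C4), 6β-(tert-butyldimethylsilyloxy) | C=C1CC[C@@H]([C@]2(C)CC[C@H](C(C)(C)OC(C)=O)O2)[C@@H](O[Si](C)(C)C(C)(C)C)[C@@H]2C(OS(=O)(=O)C(F)(F)F)=CC[C@@H]12 | intermediate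
27 | 6-O-(tert-butyldimethylsilyl) ether of the target | C=C1CC[C@@H]([C@]2(C)CC[C@H](C(C)(C)OC(C)=O)O2)[C@@H](O[Si](C)(C)C(C)(C)C)[C@@H]2C(C)=CC[C@@H]12 | intermediate
28 | CNP0302132.4: H-1 α, H-5 β, 6β-OH, 7β-oxolanyl, C3=C4 methyl alkene, C10 methylene, tertiary acetate on C15 | C=C1CC[C@@H]([C@]2(C)CC[C@H](C(C)(C)OC(C)=O)O2)[C@@H](O)[C@@H]2C(C)=CC[C@@H]12 | target

**Step count**

Total: 20 steps. Longest linear sequence: 17 steps (steps 1–4 and 8–20); steps 5–7 form the three-step oxolane branch.

**Steps most likely to fail**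

Step 10. The sodium oxyallyl species may be captured by trifluoroethanol or collapse by Favorskii contraction faster than it adds to the unactivated diene, and facial discrimination by C4 may be incomplete. The fallback sets out from 13. Dichloromethyllithium (CH2Cl2, LiN(i-Pr)2, THF, −78 °C) converts the ester into the dichloromethyl ketone F1. The same alkoxide conditions then generate a chlorine-stabilised, longer-lived oxyallyl cation, a known variant that reacts better with weak dienes, and its (4+3) closure gives the 9-chloro cycloadduct F2. Reductive dechlorination with Zn–Cu couple and NH4Cl in MeOH comes back to the route at 16.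

Step 11. Borane may arrive on the β face of C6=C7, which would put H-7 on the wrong side, or may add sluggishly to the hindered alkene. The fallback sets out from 16 and uses that same β preference. Epoxidation with m-chloroperbenzoic acid (NaHCO3, CH2Cl2, 0 °C) gives the β-epoxide F3. Meinwald rearrangement with BF3·OEt2 (CH2Cl2, −78 °C) opens it at the tertiary C7, and the α-hydrogen of C6 shifts to C7 with inversion, so H-7 becomes α and C6 becomes the ketone. This comes back to the route at 19 and is complementary in facial demand to the hydroboration.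

Step 14. Hydride delivery may occur from the β face, or with poor facial selectivity, and give the 6α-carbinol. The fallback sets out from 20 and sets C6 by substitution instead of by carbonyl-face selection. The ketone is reduced with whichever hydride gives the 6α-carbinol F4 cleanly. Mitsunobu inversion with 4-nitrobenzoic acid, PPh3 and diisopropyl azodicarboxylate (the acid of choice for hindered carbinols) gives the inverted 6β-(4-nitrobenzoate) F5. Brief methanolysis with K2CO3 in MeOH at 0 °C, which spares the tertiary acetate, comes back to the route at 21.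

**Further compounds**

F1 | step 10 | (6S,7E)-9-[(2S,5R)-5-(2-acetoxypropan-2-yl)-2-methyloxolan-2-yl]-1,1-dichloro-6-(triethylsilyloxy)deca-7,9-dien-2-one | ClC(Cl)C(=O)CCC[C@H](O[Si](CC)(CC)CC)/C=C/C(=C)[C@]1(C)CC[C@H](C(C)(C)OC(C)=O)O1
F2 | step 10 | 9-chloro derivative of cycloadduct 16 (C9 epimers) | O=C1C(Cl)CC([C@]2(C)CC[C@H](C(C)(C)OC(C)=O)O2)=C[C@@H]2[C@@H](O[Si](CC)(CC)CC)CC[C@@H]12
F3 | step 11 | 6β,7β-epoxide of 16 | O=C1CC[C@@]2([C@]3(C)CC[C@H](C(C)(C)OC(C)=O)O3)O[C@H]2[C@@H]2[C@@H](O[Si](CC)(CC)CC)CC[C@@H]12
F4 | step 14 | 10-methylene-6α-carbinol (C6 epimer of 21) | C=C1CC[C@@H]([C@]2(C)CC[C@H](C(C)(C)OC(C)=O)O2)[C@H](O)[C@@H]2[C@@H](O[Si](CC)(CC)CC)CC[C@@H]12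
F5 | step 14 | 6β-(4-nitrobenzoate) of 21 | C=C1CC[C@@H]([C@]2(C)CC[C@H](C(C)(C)OC(C)=O)O2)[C@@H](OC(=O)c3ccc(cc3)[N+](=O)[O-])[C@@H]2[C@@H](O[Si](CC)(CC)CC)CC[C@@H]12
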